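## The problem

The target is a tetracyclic ketone built on the central arene, ring B. Its B1–B2 edge carries a seven-membered ketone ring that also holds ring A (Ca, A1, A6, Cb, Cc, B1, B2), and its B1–B6 edge carries an indane ring (Cc, Ce, Cd). The sp3 carbon Cc therefore belongs to both carbocycles.

Four contiguous benzylic methines must be set as Cb S, Cc R, Ce S, Cd S. This is all-trans around the cyclopentane, with the Cb aryl on the face of the seven-membered ring away from Ce (H at Cb anti to H at Cc).

Only Cc can be fixed cleanly by an external chiral element. Ce is its neighbour and can be relayed from it, Cd is the thermodynamically preferred trans position next to Ce, and Cb has to be read from the folded tricyclic system.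

The eight phenols are oxidation-prone and must travel as ethers. Three of the rings are resorcinol-type nucleophiles and every benzylic carbon is a potential cation. In particular, the 3,5-dioxygenated aryl on Cd sits cis-1,3 to Cb on the all-trans indane. A cation at Cb would be captured by it to give a bicyclo[3.2.1]octane unless that ring is switched off.

A carbonyl group on Cb makes Cc epimerisable. This is tolerable only once the indane exists, because the trans arrangement is then the stable one.

The feature that makes the key step possible: Cd is a diarylmethine on B6, and Ce is a benzylic methine bearing a 4-oxygenated aryl. The path B6–B1–Cc–Ce puts a diaryl carbene at Cd five atoms from a hydridic Ce–H bond, so a 1,5 C–H insertion closes the indane.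

## Retrosynthesis

**Protecting groups (29 from 28 from 27).** Six phenols are carried as methyl ethers, which survive lithium reagents, the carbene, t-BuOK and acid, and are cleaved last with BBr3 (28 to 29). The two phenols of the Cd aryl are handled separately. They are MOM ethers while base and organolithium chemistry is needed and tosylates (27) while cation chemistry is needed. The tosylates come off before the BBr3 step (27 to 28), because the hexamethyl ether tolerates hot hydroxide far better than the free octaphenol would.

**Cb–A6, the seven-membered ring (27 from 26).** The ring is cut at Cb–A6. Forward, the p-methoxybenzyl cation from carbinol 26 is attacked by ring A, which is already tied to B2 through the Ca ketone.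

- The neighbouring cut (ring A added at Cb first, intermolecular arylation of an open-chain Cb cation by anisole, then acylation at B2) was rejected for three reasons. It offers no predictable facial bias at Cb, it has an anthrone-type closure as competitor, and the Cb cation would be captured by the resorcinol ring on Cd.
- With the tether in place, the ring-closing transition state puts the anisyl group and ring A on either side of the Cc hydrogen, away from the five-membered ring. This is the target configuration at Cb.
- The step requires that the Cd aryl be non-nucleophilic, hence the tosylates. Precursor 26 lacks one ring and one stereocentre.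

**Cb–aryl bond and group exchange (26 from 24 and 25; 24 from 23 from 22 from 21).** The Cb–anisyl bond is cut to aldehyde 24 and Grignard reagent 25. Carbonyl addition is used because it needs no cation. Aldehyde 24 comes from alcohol 23 by oxidation, 23 from triol 22 by phenol-selective tosylation, and 22 from 21 by one acid treatment that removes the TBS ether and both MOM groups. The forward steps require chemoselectivity only: aldehyde over a hindered diaryl ketone, and phenol over primary alcohol.

**Ca–B2 (21 from 18 and 19).** The ketone is cut at Ca–B2 to the aryllithium from bromide 18 and Weinreb amide 19. A Friedel–Crafts acylation of the bromine-free indane would have to choose among B2, B4 and the three free positions of the Cd aryl. A bromine placed at B2 early settles the regiochemistry. Precursor 18 is the key-step product with all three indane stereocentres in place.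

**Cd–Ce, the indane (18 from 16, by way of 17).** The five-membered ring is cut at Cd–Ce, giving diaryldiazomethane 16.

- Cationic closure onto B6 would need an acyclic Ce–Cd chain with two stereocentres built first. An indenone annulation would give a flat ring with no stereocentres.
- The carbene insertion uses a C–H bond as the functional group, so Ce needs no handle and arrives by a simple enolate benzylation.
- The step requires insertion at Ce–H and not at the two other 1,5 C–H sites, and relay of configuration from Cc to Ce.
- The kinetic product at Cd is expected to be the cis isomer 17. It is therefore equilibrated in the same flask with t-BuOK in DMSO to the all-trans indane 18. This is why the phenols of the Cd aryl are MOM ethers at this stage.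

**The diazo compound (16 from 15 from 10 and 12; 12 from 11).** Diazo compound 16 comes from hydrazone 15 by oxidation. The hydrazone of a di-ortho-substituted benzophenone is hard to make by condensation. The C=N bond is therefore made by adding the aryllithium 13 from dibromide 10 to nitrile 12, and the N–H ketimine 14 is transiminated with hydrazine. Both bromines of 10 are equivalent by rotation, so one exchange gives a single species and leaves the second bromine as the B2 handle. Nitrile 12 is the bis-MOM ether of commercial 11.

**The Cc stereocentre (10 from 9 from 8 from 7 from 4 and 5; 4 from 1 and 2).** Dibromide 10 comes from silyl ether 9 by twofold bromination, 9 from alcohol 8, and 8 from imide 7 by reduction. Imide 7 is cut at Cc–Ce to the enolate of imide 4 and 4-methoxybenzyl bromide 5. This is an auxiliary-controlled benzylation, which fixes the absolute configuration of the whole molecule from acid 1 and oxazolidinone 2.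

## Roads not taken

**Alternative 1:** aryne insertion into an indanone.

- The cut: Cc–B1 and Ca–B2 are cut together, leading to indanone β-keto ester A2 (ring A, Ca, Cb, Cc in a five-membered ring) and the 3,5-dimethoxybenzyne precursor A3.
- Forward step: fluoride releases the aryne. The enolate of A2 adds through Cc at B1, the aryl anion at B2 closes onto Ca, and the four-membered alkoxide fragments to the dibenzosuberone A1.
- Merits: two skeletal bonds and the difficult seven-membered ring form in one metal-free operation. The Cb/Cc relationship is set by protonation of an ester enolate and can be equilibrated to trans.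
- Weak points:
  - In A1, Ce is only an ester carbon and B6 is a C–H. Three more C–C bonds and both indane stereocentres (Ce, Cd) must be made late, beside the Ca ketone, by cation and hydride chemistry.
  - The absolute configuration would have to come from an enantioselective synthesis of A2, which is a separate unsolved problem.
  - A 3-aryl-substituted indanone ester is a hindered partner for an aryne flanked by a methoxy group.
- Comparison: in skeletal economy this road is better than the chosen one, whose key step makes one bond and the easy five-membered ring. The chosen plan sets against it a single auxiliary step that fixes Cc, relay to Ce, a thermodynamic Cd and a ring-controlled Cb.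

**Alternative 2:** ring reorganisation by 1,2-aryl shift.

- The cut: the Cc–B1 bond is traced back to a Cb–B1 bond in the six/six isomer A5, an anthrone with a peri-fused six-membered ring, quaternary Cb and a hydroxyl on Cc.
- Forward step: activation of the hydroxyl with Tf2O and a hindered pyridine base makes B1 migrate from Cb to Cc. The anthrone ring expands to seven members and the peri ring contracts to five. Et3SiH reduces the diaryl cation left at Cb, giving A4.
- Merits: both odd-sized rings arise in one late step from a skeleton reachable by ordinary six-ring Friedel–Crafts chemistry. An anti migration transfers configuration to Cc.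
- Weak points:
  - A5 has four stereocentres, one of them quaternary, and is no easier to make than the target.
  - The leaving group must lie anti to the ring bond Cb–B1, otherwise elimination or another shift takes over.
  - The silane should deliver hydride to the face of the Cb cation away from the five-membered ring. This would put the Cb hydrogen cis to the Cc hydrogen, the opposite of what the target needs.
  - After the shift the Cb cation sits cis-1,3 to the electron-rich Cd aryl, which can capture it.
  - A4 still carries a mesylate that needs its own removal.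
- Comparison: if A5 were available this road would be shorter at the end and more striking. The chosen plan sets against it a kinetically and thermodynamically favoured Cb configuration and intermediates that are each simple to reach.

**Alternative 3:** three-component indenone annulation.

- The cut: B6–Cd and Ce–Cc are cut, leading to dibromo aldehyde A7 and diaryl alkyne A8.
- Forward step: Pd(OAc)2 with NaOAc and Bu4NCl in DMF. Arylpalladium formation at one bromine, alkyne insertion and addition of the vinylpalladium to the aldehyde give indenone A6.
- Merits: the complete indane carbon skeleton, including a bromine at B2, comes in one step from three cheap pieces. The chosen route needs eight steps to reach the same stage, so this road is clearly superior in convergence and step count.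
- Weak points:
  - The two aryl groups of A8 differ little in size or polarisation, so both regioisomers of insertion are to be expected.
  - A6 is flat. Cc is a ketone carbon that still needs Cb, and the tetrasubstituted enone must be turned into three contiguous stereocentres with absolute control. Hydrogenation gives the cis-2,3 arrangement and no reliable enantioselective reduction of such a hindered indenone can be counted on.
- Comparison: the chosen plan sets against the shorter skeleton assembly a defined regiochemistry (each aryl is placed by its own bond-forming step) and a stereochemical chain in which every centre has a named controlling element.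

Key step: step 9

## Route

Assumption: Rh2(PTAD)4, which is Rh2[(1-adamantyl)(N-phthalimido)acetate]4, is used as the catalyst enantiomer matched to the S configuration at Cc. Whichever one proves matched, nothing else changes, since Cd is equilibrated afterwards.

Assumption: Weinreb amide 19 and Grignard reagent 25 (THF solution) are bought.

Step 1
Reactants: 1 3,5-dimethoxyphenylacetic acid; 2 (S)-4-benzyloxazolidin-2-one
Product: 4 (S)-4-benzyl-3-[(3,5-dimethoxyphenyl)acetyl]oxazolidin-2-one, via mixed pivalic anhydride 3 (not isolated)
Conditions: t-BuCOCl, Et3N, THF, −20 °C; then 2, LiCl, rt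
Reagents that add atoms: none
Why: Mixed-anhydride N-acylation of an oxazolidinone; the hindered pivaloyl carbonyl is not attacked, so only the arylacetyl group is transferred. No stereocentre is formed.

Step 2
Reactants: 4 (S)-4-benzyl-3-[(3,5-dimethoxyphenyl)acetyl]oxazolidin-2-one; 5 4-methoxybenzyl bromide
Product: 7 (S)-4-benzyl-3-[(2S)-2-(3,5-dimethoxyphenyl)-3-(4-methoxyphenyl)propanoyl]oxazolidin-2-one, via sodium Z-enolate 6 (not isolated)
Conditions: NaN(SiMe3)2, THF, −78 °C; then 5, −78 → −40 °C
Reagents that add atoms: none
Why: Evans asymmetric alkylation: the chelated Z-enolate is shielded on one face by the C4 benzyl group and is benzylated from the other, which sets Cc as S. The reactive benzylic bromide allows a temperature at which the acidic α-aryl product does not re-enolise.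

Step 3
Reactants: 7 (S)-4-benzyl-3-[(2S)-2-(3,5-dimethoxyphenyl)-3-(4-methoxyphenyl)propanoyl]oxazolidin-2-one
Product: 8 (2S)-2-(3,5-dimethoxyphenyl)-3-(4-methoxyphenyl)propan-1-ol
Conditions: LiBH4, MeOH (1 equiv), Et2O/THF, 0 °C
Reagents that add atoms: none
Why: Reductive cleavage of the imide at the exocyclic carbonyl by LiBH4; the cold, non-basic conditions leave the α-aryl stereocentre untouched and return auxiliary 2.

Step 4
Reactants: 8 (2S)-2-(3,5-dimethoxyphenyl)-3-(4-methoxyphenyl)propan-1-ol
Product: 9 tert-butyl{[(2S)-2-(3,5-dimethoxyphenyl)-3-(4-methoxyphenyl)propyl]oxy}dimethylsilane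
Conditions: TBSCl, imidazole, DMF, rt
Reagents that add atoms: tert-butyldimethylsilyl chloride, CC(C)(C)[Si](C)(C)Cl
Why: Standard silylation of a primary alcohol; the bulky silyl ether tolerates the lithium reagents, hydrazine, MnO2, the carbene and t-BuOK that follow and shields the adjacent OCH2 hydrogens.

Step 5
Reactants: 9 tert-butyl{[(2S)-2-(3,5-dimethoxyphenyl)-3-(4-methoxyphenyl)propyl]oxy}dimethylsilane
Product: 10 tert-butyl{[(2S)-2-(2,6-dibromo-3,5-dimethoxyphenyl)-3-(4-methoxyphenyl)propyl]oxy}dimethylsilane
Conditions: NBS (2.1 equiv), MeCN, 0 °C → rt, dark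
Reagents that add atoms: N-bromosuccinimide, O=C1CCC(=O)N1Br
Why: Electrophilic aromatic bromination: in a 5-alkyl-1,3-dimethoxybenzene the two positions para to a methoxy group are the most reactive, the position between the methoxy groups the least, and the anisole ring is far slower. Two equivalents therefore give the 2,6-dibromide (B2 and B6).

Step 6
Reactants: 11 3,5-dihydroxybenzonitrile
Product: 12 3,5-bis(methoxymethoxy)benzonitrile
Conditions: MOMCl, i-Pr2NEt, CH2Cl2, 0 °C → rt
Reagents that add atoms: chloromethyl methyl ether, COCCl
Why: O-Alkylation of phenols with chloromethyl methyl ether; the MOM ethers survive organolithiums, the carbene and t-BuOK, and fall to acid together with the TBS group in step 11.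

Step 7
Reactants: 10 tert-butyl{[(2S)-2-(2,6-dibromo-3,5-dimethoxyphenyl)-3-(4-methoxyphenyl)propyl]oxy}dimethylsilane; 12 3,5-bis(methoxymethoxy)benzonitrile
Product: 15 hydrazone of {3-bromo-2-[(2S)-1-(tert-butyldimethylsilyloxy)-3-(4-methoxyphenyl)propan-2-yl]-4,6-dimethoxyphenyl}[3,5-bis(methoxymethoxy)phenyl]methanone, via aryllithium 13 (not isolated), via N–H ketimine 14 (not isolated)
Conditions: n-BuLi (1.0 equiv), THF, −78 °C; 12, −78 → 0 °C; MeOH; then N2H4·H2O, AcOH (cat.), EtOH, 70 °C
Reagents that add atoms: hydrazine monohydrate, NN.O
Why: Bromine–lithium exchange (the two bromines are equivalent by rotation about B1–Cc, so one equivalent gives a single monolithio species), addition of the aryllithium to the nitrile, and transimination of the N–H ketimine by hydrazine. This gives the hydrazone of a di-ortho-substituted benzophenone without a slow condensation at the hindered ketone. At −78 °C exchange and addition outrun silyl migration from the neighbouring silyl ether.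

Step 8
Reactants: 15 hydrazone of {3-bromo-2-[(2S)-1-(tert-butyldimethylsilyloxy)-3-(4-methoxyphenyl)propan-2-yl]-4,6-dimethoxyphenyl}[3,5-bis(methoxymethoxy)phenyl]methanone
Product: 16 {3-bromo-2-[(2S)-1-(tert-butyldimethylsilyloxy)-3-(4-methoxyphenyl)propan-2-yl]-4,6-dimethoxyphenyl}[3,5-bis(methoxymethoxy)phenyl]diazomethane
Conditions: MnO2, MgSO4, CH2Cl2, rt, dark; filter, use the solution at once
Reagents that add atoms: none
Why: Dehydrogenation of a diaryl ketone hydrazone to the diaryldiazomethane with MnO2; the two ortho substituents slow azine formation.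

Step 9
Reactants: 16 {3-bromo-2-[(2S)-1-(tert-butyldimethylsilyloxy)-3-(4-methoxyphenyl)propan-2-yl]-4,6-dimethoxyphenyl}[3,5-bis(methoxymethoxy)phenyl]diazomethane
Product: 18 tert-butyl{[(1S,2R,3S)-7-bromo-3-[3,5-bis(methoxymethoxy)phenyl]-4,6-dimethoxy-2-(4-methoxyphenyl)-2,3-dihydro-1H-inden-1-yl]methoxy}dimethylsilane (all-trans indane), via 2,3-cis indane 17 (not isolated)
Conditions: Rh2(PTAD)4 (1 mol %, matched enantiomer), 4 Å MS, CH2Cl2, −20 °C → rt; evaporate; then t-BuOK (1.5 equiv), DMSO, rt, argon
Reagents that add atoms: none
Why: The rhodium carboxylate decomposes 16 to a diaryl (donor/donor) carbene at Cd, which inserts into a benzylic C–H bond of the Ce methylene through a concerted but asynchronous, hydride-transfer-like three-centre transition state with retention at Ce, forming Cd–Ce. The closest known reaction type is the enantioselective intramolecular 1,5 C–H insertion of donor/donor rhodium carbenes that gives indanes and dihydrobenzofurans. The five-membered ring (Cd, B6, B1, Cc, Ce) closes by this 1,5 insertion, with the tether running through the arene edge B6–B1. Ce is controlled by Cc: the transition state that turns the anisyl group away from the silyloxymethyl arm on the forming ring avoids eclipsing, and the matched chiral carboxylates select the same diastereotopic hydrogen. At Cd this catalyst class turns the substituent of the inserting carbon away from the metal, so the kinetic product is expected to be the cis isomer 17. Cd is therefore set thermodynamically: t-BuOK in DMSO reversibly removes only the doubly benzylic Cd–H and should funnel the material to the all-trans indane 18. The step needs insertion at Ce–H and not at the two other 1,5 sites: the p-anisyl benzylic methylene is the best hydride donor, the OCH2 of the arm is shielded by the tert-butyldimethylsilyl group, and the ortho methoxy C–H bonds are primary. The bromine at B2 and the MOM ethers are spectators.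

Step 10
Reactants: 18 all-trans indane (as above); 19 N-methoxy-N-methyl-3,5-dimethoxybenzamide
Product: 21 {(1S,2R,3S)-1-[3,5-bis(methoxymethoxy)phenyl]-3-[(tert-butyldimethylsilyloxy)methyl]-5,7-dimethoxy-2-(4-methoxyphenyl)-2,3-dihydro-1H-inden-4-yl}(3,5-dimethoxyphenyl)methanone (ring A ketone at B2; Cc S, Ce R, Cd S), via aryllithium 20 (not isolated)
Conditions: t-BuLi (2.1 equiv), THF, −78 °C; then 19, −78 → 0 °C; H2O
Reagents that add atoms: none
Why: Bromine–lithium exchange followed by acylation of the aryllithium with a Weinreb amide, whose chelated tetrahedral intermediate prevents over-addition. The bromine placed at B2 in step 5 makes the Ca–B2 bond regiospecific.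

Step 11
Reactants: 21 ring A ketone (as above)
Product: 22 {(1S,2R,3S)-1-(3,5-dihydroxyphenyl)-3-(hydroxymethyl)-5,7-dimethoxy-2-(4-methoxyphenyl)-2,3-dihydro-1H-inden-4-yl}(3,5-dimethoxyphenyl)methanone (triol)
Conditions: HCl (3 M aq), MeOH/THF, 45 °C
Reagents that add atoms: none
Why: Acid hydrolysis of the two aryl MOM acetals and of the primary TBS ether in one operation; the methyl ethers, the diaryl ketone and the three C–H stereocentres are stable to aqueous HCl.

Step 12
Reactants: 22 triol (as above)
Product: 23 bis(4-methylbenzenesulfonate) of 22 at the two phenols of the Cd aryl (primary alcohol free)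
Conditions: TsCl (2.3 equiv), K2CO3, acetone, rt
Reagents that add atoms: 4-methylbenzenesulfonyl chloride, Cc1ccc(cc1)S(=O)(=O)Cl
Why: Sulfonylation of phenoxides under carbonate conditions, which do not touch the primary alcohol. The two tosylates turn the resorcinol ring on Cd into an electron-poor arene that cannot capture the Cb cation in step 15.

Step 13
Reactants: 23 bis(tosylate) alcohol (as above)
Product: 24 keto aldehyde: 23 with the CH2OH on Cc oxidised to CHO (Cc S, Ce R, Cd S)
Conditions: Dess–Martin periodinane, NaHCO3, CH2Cl2, 0 °C; use crude
Reagents that add atoms: none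
Why: Dess–Martin oxidation of a primary alcohol under buffered conditions; any epimerisation at Cc returns to the trans arrangement, which is the stable one on the indane. The keto aldehyde is not exposed to acid, which could condense it to a benzopyrylium salt.

Step 14
Reactants: 24 keto aldehyde (as above); 25 4-methoxyphenylmagnesium bromide
Product: 26 Cb carbinol: 24 with CHO converted to CH(OH)(4-methoxyphenyl), mixture of epimers at Cb
Conditions: 25 (1.3 equiv), THF, −78 °C; aq NH4Cl
Reagents that add atoms: none
Why: Grignard 1,2-addition to the aldehyde, which is far more electrophilic than the di-ortho-substituted, electron-rich diaryl ketone; aryl tosylates do not react without a nickel or palladium catalyst. The carbinol configuration is irrelevant because Cb is ionised in the next step.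

Step 15
Reactants: 26 Cb carbinol (as above)
Product: 27 tetracyclic ketone: hexa-O-methyl ether of the target with the two phenols of the Cd aryl as tosylates (Cb S, Cc R, Ce S, Cd S)
Conditions: TfOH (0.2 equiv), (CF3)2CHOH/CH2Cl2, 0 °C → rt
Reagents that add atoms: none
Why: Intramolecular Friedel–Crafts alkylation: the p-methoxybenzyl cation at Cb is attacked by the ortho position of ring A (para to one methoxy group), closing the seven-membered ring at Cb–A6, and the tosylated aryl on Cd cannot compete. In the ring-closing transition state the anisyl group and ring A flank the Cc hydrogen, away from the five-membered ring, which sets Cb as S with H at Cb anti to H at Cc. Elimination to the styrene and capture of the cation by the ketone oxygen are reversible under the acid.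

Step 16
Reactants: 27 tetracyclic ketone bis(tosylate) (as above)
Product: 28 hexa-O-methyl ether of the target with the two phenols of the Cd aryl free
Conditions: KOH, MeOH/THF, 65 °C, argon; then dilute HCl
Reagents that add atoms: none
Why: Hydroxide cleaves aryl sulfonates at sulfur; the methyl ethers and the ketone are stable. Any base-mediated exchange at Cb (γ to the ketone through ring A) can only favour the same, less hindered epimer.

Step 17
Reactants: 28 hexamethyl ether diphenol (as above)
Product: 29 target CNP0116600.1 (octaphenol; Cb S, Cc R, Ce S, Cd S)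
Conditions: BBr3 (excess), CH2Cl2, −78 °C → rt; then MeOH, H2O
Reagents that add atoms: none
Why: Lewis acid cleavage of the six aryl methyl ethers with BBr3, the usual last step for permethylated polyphenols of this family. The C–H stereocentres are not touched, and low temperature should keep the benzylic C–C bonds intact.

## Compound list

1 | 3,5-dimethoxyphenylacetic acid | COc1cc(CC(=O)O)cc(OC)c1 | starting material
2 | (S)-4-benzyloxazolidin-2-one | O=C1N[C@@H](Cc2ccccc2)CO1 | starting material
3 | (3,5-dimethoxyphenyl)acetic pivalic anhydride | COc1cc(CC(=O)OC(=O)C(C)(C)C)cc(OC)c1 | intermediate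
4 | (S)-4-benzyl-3-[(3,5-dimethoxyphenyl)acetyl]oxazolidin-2-one | COc1cc(CC(=O)N2[C@@H](Cc3ccccc3)COC2=O)cc(OC)c1 | intermediate
5 | 4-methoxybenzyl bromide | COc1ccc(CBr)cc1 | starting material
6 | sodium (Z)-enolate of 4 | [Na+].COc1cc(/C=C(\[O-])N2[C@@H](Cc3ccccc3)COC2=O)cc(OC)c1 | intermediate
7 | (S)-4-benzyl-3-[(2S)-2-(3,5-dimethoxyphenyl)-3-(4-methoxyphenyl)propanoyl]oxazolidin-2-one | COc1cc(cc(OC)c1)[C@H](Cc1ccc(OC)cc1)C(=O)N1[C@@H](Cc2ccccc2)COC1=O | intermediate
8 | (2S)-2-(3,5-dimethoxyphenyl)-3-(4-methoxyphenyl)propan-1-ol | COc1cc(cc(OC)c1)[C@@H](CO)Cc1ccc(OC)cc1 | intermediate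
9 | tert-butyl{[(2S)-2-(3,5-dimethoxyphenyl)-3-(4-methoxyphenyl)propyl]oxy}dimethylsilane | COc1cc(cc(OC)c1)[C@@H](CO[Si](C)(C)C(C)(C)C)Cc1ccc(OC)cc1 | intermediate
10 | tert-butyl{[(2S)-2-(2,6-dibromo-3,5-dimethoxyphenyl)-3-(4-methoxyphenyl)propyl]oxy}dimethylsilane | COc1cc(OC)c(Br)c(c1Br)[C@@H](CO[Si](C)(C)C(C)(C)C)Cc1ccc(OC)cc1 | intermediate
11 | 3,5-dihydroxybenzonitrile | N#Cc1cc(O)cc(O)c1 | starting material
12 | 3,5-bis(methoxymethoxy)benzonitrile | N#Cc1cc(OCOC)cc(OCOC)c1 | intermediate
13 | monolithio species from 10 (lithium at B6, bromine at B2) | COc1cc(OC)c(Br)c(c1[Li])[C@@H](CO[Si](C)(C)C(C)(C)C)Cc1ccc(OC)cc1 | intermediate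
14 | N–H ketimine: {3-bromo-2-[(2S)-1-(tert-butyldimethylsilyloxy)-3-(4-methoxyphenyl)propan-2-yl]-4,6-dimethoxyphenyl}[3,5-bis(methoxymethoxy)phenyl]methanimine | N=C(c1cc(OCOC)cc(OCOC)c1)c1c(OC)cc(OC)c(Br)c1[C@@H](CO[Si](C)(C)C(C)(C)C)Cc1ccc(OC)cc1 | intermediate
15 | hydrazone of the corresponding diaryl ketone | NN=C(c1cc(OCOC)cc(OCOC)c1)c1c(OC)cc(OC)c(Br)c1[C@@H](CO[Si](C)(C)C(C)(C)C)Cc1ccc(OC)cc1 | intermediate
16 | diaryldiazomethane (precursor of the key step) | [N-]=[N+]=C(c1cc(OCOC)cc(OCOC)c1)c1c(OC)cc(OC)c(Br)c1[C@@H](CO[Si](C)(C)C(C)(C)C)Cc1ccc(OC)cc1 | intermediate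
17 | (1S,2R,3R)-indane, Cd aryl cis to Ce aryl (kinetic insertion product) | CC(C)(C)[Si](C)(C)OC[C@@H]1c2c(Br)c(OC)cc(OC)c2[C@@H](c2cc(OCOC)cc(OCOC)c2)[C@H]1c1ccc(OC)cc1 | intermediate
18 | tert-butyl{[(1S,2R,3S)-7-bromo-3-[3,5-bis(methoxymethoxy)phenyl]-4,6-dimethoxy-2-(4-methoxyphenyl)-2,3-dihydro-1H-inden-1-yl]methoxy}dimethylsilane (all-trans) | CC(C)(C)[Si](C)(C)OC[C@@H]1c2c(Br)c(OC)cc(OC)c2[C@H](c2cc(OCOC)cc(OCOC)c2)[C@H]1c1ccc(OC)cc1 | intermediate
19 | N-methoxy-N-methyl-3,5-dimethoxybenzamide | CON(C)C(=O)c1cc(OC)cc(OC)c1 | starting material
20 | aryllithium from 18 (lithium at B2) | CC(C)(C)[Si](C)(C)OC[C@@H]1c2c([Li])c(OC)cc(OC)c2[C@H](c2cc(OCOC)cc(OCOC)c2)[C@H]1c1ccc(OC)cc1 | intermediate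
21 | all-trans indane with a 3,5-dimethoxybenzoyl group at B2, TBS and MOM ethers intact | CC(C)(C)[Si](C)(C)OC[C@@H]1c2c(C(=O)c3cc(OC)cc(OC)c3)c(OC)cc(OC)c2[C@H](c2cc(OCOC)cc(OCOC)c2)[C@H]1c1ccc(OC)cc1 | intermediate
22 | triol: 21 without TBS and MOM groups | OC[C@@H]1c2c(C(=O)c3cc(OC)cc(OC)c3)c(OC)cc(OC)c2[C@H](c2cc(O)cc(O)c2)[C@H]1c1ccc(OC)cc1 | intermediate
23 | bis(tosylate) of 22 at the Cd aryl phenols | OC[C@@H]1c2c(C(=O)c3cc(OC)cc(OC)c3)c(OC)cc(OC)c2[C@H](c2cc(OS(=O)(=O)c3ccc(C)cc3)cc(OS(=O)(=O)c3ccc(C)cc3)c2)[C@H]1c1ccc(OC)cc1 | intermediate
24 | keto aldehyde (CHO on Cc) | O=C[C@@H]1c2c(C(=O)c3cc(OC)cc(OC)c3)c(OC)cc(OC)c2[C@H](c2cc(OS(=O)(=O)c3ccc(C)cc3)cc(OS(=O)(=O)c3ccc(C)cc3)c2)[C@H]1c1ccc(OC)cc1 | intermediate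
25 | 4-methoxyphenylmagnesium bromide | COc1ccc([Mg]Br)cc1 | starting material
26 | Cb carbinol, CH(OH)(4-methoxyphenyl) on Cc, both Cb epimers | COc1ccc(cc1)C(O)[C@@H]1c2c(C(=O)c3cc(OC)cc(OC)c3)c(OC)cc(OC)c2[C@H](c2cc(OS(=O)(=O)c3ccc(C)cc3)cc(OS(=O)(=O)c3ccc(C)cc3)c2)[C@H]1c1ccc(OC)cc1 | intermediate
27 | tetracyclic ketone, hexamethyl ether, bis(tosylate) on the Cd aryl (Cb S, Cc R, Ce S, Cd S) | O=C1c2cc(OC)cc(OC)c2[C@H](c2ccc(OC)cc2)[C@@H]2c3c1c(OC)cc(OC)c3[C@H](c1cc(OS(=O)(=O)c4ccc(C)cc4)cc(OS(=O)(=O)c4ccc(C)cc4)c1)[C@H]2c1ccc(OC)cc1 | intermediate
28 | tetracyclic ketone, hexamethyl ether, free 3,5-dihydroxyphenyl on Cd | O=C1c2cc(OC)cc(OC)c2[C@H](c2ccc(OC)cc2)[C@@H]2c3c1c(OC)cc(OC)c3[C@H](c1cc(O)cc(O)c1)[C@H]2c1ccc(OC)cc1 | intermediate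
29 | CNP0116600.1 (Cb S, Cc R, Ce S, Cd S) | O=C1c2cc(O)cc(O)c2[C@H](c2ccc(O)cc2)[C@@H]2c3c1c(O)cc(O)c3[C@H](c1cc(O)cc(O)c1)[C@H]2c1ccc(O)cc1 | target

## Step count and least certain steps

Total steps: 17 (16 in the main line plus step 6, the preparation of nitrile 12). Longest linear sequence: 16 steps (steps 1–5 and 7–17).

**Step 9 (key step).** The most likely failure is misdirected insertion: the carbene may attack the OCH2 hydrogens of the silyloxymethyl arm, which are also 1,5-related and oxygen-activated, so that the wrong five-membered ring forms. The fallback makes those hydrogens electron-poor. It sets out from 16. Fluoride (Bu4NF, THF, 0 °C) removes the silyl group to give the hydroxy diazo compound F1. Acylation with pivaloyl chloride, Et3N and DMAP, under which a diaryldiazomethane is stable, gives the pivalate diazo compound F2. Its acyloxy group deactivates the adjacent C–H bonds, and the rhodium-catalysed insertion should then give the pivalate indane F3. Methanolysis (K2CO3, MeOH) gives the indane alcohol F4, and silylation (TBSCl, imidazole) returns to 17, which is equilibrated to 18 as in step 9.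

**Step 15.** Ring A is deactivated by its ketone. The cation at Cb may therefore sit as the styrene or as the cyclic oxocarbenium ion and oligomerise before the seven-membered ring closes, or close with poor facial selectivity. The fallback inverts the order of the two bonds at Cb. It sets out from aldehyde 24. A Lewis acid (Me2AlCl, CH2Cl2, −78 °C) activates the aldehyde, a stronger electrophile than the benzyl cation, for intramolecular hydroxyalkylation of ring A, giving the tetracyclic carbinol F5. Ionisation of F5 with catalytic TfOH in anisole then brings in the anisyl group as an external nucleophile on the ring face away from the five-membered ring, returning to 27.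

**Step 10.** The aryllithium at B2 is flanked by a methoxy group and the substituted indane carbon. Addition to the Weinreb amide may be slower than proton transfer or silyl migration. The fallback uses a smaller electrophile and an oxidation. From 18, the aryllithium 20 is quenched with 3,5-dimethoxybenzaldehyde to give the diaryl carbinol F6 (both Ca epimers), and oxidation with MnO2 or Dess–Martin periodinane returns to 21.

**Step 17.** Once the Cd aryl is a free resorcinol, the Lewis and Brønsted acid of the demethylation could reopen the Cb–aryl bonds and let that ring capture the cation, or cleavage of the six ethers could stall. The fallback changes the order of the last two steps. From 27, BBr3 is applied while the Cd aryl is still deactivated, giving the hexaphenol bis(tosylate) F7. The sulfonates are then cleaved with KOH in degassed MeOH under argon, returning to 29.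

**Step 2.** The α-aryl imide is acidic. Enolate equilibration during alkylation or work-up would erode the configuration at Cc, on which every later stereocentre depends. The fallback sets Cc by hydrogenation and sets out from 1. Perkin condensation with 4-methoxybenzaldehyde (Ac2O, Et3N, 120 °C) gives the E-acrylic acid F8. Asymmetric hydrogenation with [Ru(OAc)2(BINAP)], using the ligand enantiomer that delivers the S acid, gives the diarylpropanoic acid F9. Reduction with BH3·THF returns to 8.

## Further compounds

F1 | step 9 | hydroxy diazo compound (16 without the silyl group) | [N-]=[N+]=C(c1cc(OCOC)cc(OCOC)c1)c1c(OC)cc(OC)c(Br)c1[C@@H](CO)Cc1ccc(OC)cc1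
F2 | step 9 | pivalate diazo compound | [N-]=[N+]=C(c1cc(OCOC)cc(OCOC)c1)c1c(OC)cc(OC)c(Br)c1[C@@H](COC(=O)C(C)(C)C)Cc1ccc(OC)cc1
F3 | step 9 | pivalate of the (1S,2R,3R)-indane (Cd aryl cis to Ce aryl) | CC(C)(C)C(=O)OC[C@@H]1c2c(Br)c(OC)cc(OC)c2[C@@H](c2cc(OCOC)cc(OCOC)c2)[C@H]1c1ccc(OC)cc1
F4 | step 9 | (1S,2R,3R)-indane alcohol | OC[C@@H]1c2c(Br)c(OC)cc(OC)c2[C@@H](c2cc(OCOC)cc(OCOC)c2)[C@H]1c1ccc(OC)cc1
F5 | step 15 | tetracyclic Cb carbinol (seven-membered ring closed, OH and H on Cb, both epimers) | O=C1c2cc(OC)cc(OC)c2C(O)[C@@H]2c3c1c(OC)cc(OC)c3[C@H](c1cc(OS(=O)(=O)c4ccc(C)cc4)cc(OS(=O)(=O)c4ccc(C)cc4)c1)[C@H]2c1ccc(OC)cc1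
F6 | step 10 | diaryl carbinol at Ca (both epimers) | CC(C)(C)[Si](C)(C)OC[C@@H]1c2c(C(O)c3cc(OC)cc(OC)c3)c(OC)cc(OC)c2[C@H](c2cc(OCOC)cc(OCOC)c2)[C@H]1c1ccc(OC)cc1
F7 | step 17 | hexaphenol with the Cd aryl as bis(tosylate) | O=C1c2cc(O)cc(O)c2[C@H](c2ccc(O)cc2)[C@@H]2c3c1c(O)cc(O)c3[C@H](c1cc(OS(=O)(=O)c4ccc(C)cc4)cc(OS(=O)(=O)c4ccc(C)cc4)c1)[C@H]2c1ccc(O)cc1
F8 | step 2 | (E)-2-(3,5-dimethoxyphenyl)-3-(4-methoxyphenyl)acrylic acid | O=C(O)/C(=C/c1ccc(OC)cc1)c1cc(OC)cc(OC)c1
F9 | step 2 | (2S)-2-(3,5-dimethoxyphenyl)-3-(4-methoxyphenyl)propanoic acid | COc1cc(cc(OC)c1)[C@@H](C(=O)O)Cc1ccc(OC)cc1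
A1 | alternative 1 | dibenzosuberone with anisyl on Cb and CO2Me on Cc | O=C1c2cc(OC)cc(OC)c2[C@H](c2ccc(OC)cc2)[C@@H](C(=O)OC)c2cc(OC)cc(OC)c12
A2 | alternative 1 | methyl 4,6-dimethoxy-3-(4-methoxyphenyl)-1-oxoindane-2-carboxylate (trans) | O=C1c2cc(OC)cc(OC)c2[C@H](c2ccc(OC)cc2)[C@H]1C(=O)OC
A3 | alternative 1 | 3,5-dimethoxy-2-(trimethylsilyl)phenyl trifluoromethanesulfonate | COc1cc(OC)c([Si](C)(C)C)c(OS(=O)(=O)C(F)(F)F)c1
A4 | alternative 2 | hepta-O-methyl mono-O-mesyl ether of the target | O=C1c2cc(OC)cc(OC)c2[C@H](c2ccc(OC)cc2)[C@@H]2c3c1c(OC)cc(OC)c3[C@H](c1cc(OC)cc(OC)c1)[C@H]2c1ccc(OS(C)(=O)=O)cc1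
A5 | alternative 2 | six/six isomer: anthrone with peri-fused six-membered ring, quaternary Cb, hydroxyl on Cc | O=C1c2cc(OC)cc(OC)c2[C@]2(c3ccc(OC)cc3)[C@@H](O)[C@H](c3ccc(OS(C)(=O)=O)cc3)[C@@H](c3cc(OC)cc(OC)c3)c3c(OC)cc(OC)c1c32
A6 | alternative 3 | 7-bromo-4,6-dimethoxy-3-(3,5-dimethoxyphenyl)-2-(4-methoxyphenyl)inden-1-one | O=C1C(c2ccc(OC)cc2)=C(c2cc(OC)cc(OC)c2)c2c(OC)cc(OC)c(Br)c12
A7 | alternative 3 | 2,6-dibromo-3,5-dimethoxybenzaldehyde | O=Cc1c(Br)c(OC)cc(OC)c1Br
A8 | alternative 3 | 1,3-dimethoxy-5-[(4-methoxyphenyl)ethynyl]benzene | COc1ccc(C#Cc2cc(OC)cc(OC)c2)cc1
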